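**Retrosynthetic overview**

- Feature used: C3 is a bare CH2 between the C4 ketone and C2, and C2 carries both O1 and ring B. The C2–C3 bond of ring C is therefore cut to a C3 carbenoid (from a diazoketone) and a benzylic C–H bond of an aryl 3,4-dimethoxybenzyl ether.
- The prenyl groups at C6 and C8 are cut last, to a 6,8-diiodide made by iodination ortho to the free 7-OH, so that no alkene is present when the carbenoid is generated.
- The diazoketone comes from 2,4-dihydroxyacetophenone by MOM protection of O4, alkylation of O2 with 3,4-dimethoxybenzyl chloride and detrifluoroacetylative diazo transfer.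
- Ring order: rings A and B are bought, ring C and the C2 stereocentre are made in the key step, and the side chains follow.

Key step: step 4

Assumption: one enantiomer of Rh2(PTTL)4, dirhodium tetrakis[N-phthaloyl-tert-leucinate], is taken to give the 2S product; that enantiomer is the one used.

**Route**

Step 1
Reactants: 1 2,4-dihydroxyacetophenone
Product: 2 1-[2-hydroxy-4-(methoxymethoxy)phenyl]ethanone
Conditions: MOMCl (1.1 equiv), K2CO3, acetone, 0 °C to rt
Reagents that add atoms: chloromethyl methyl ether, COCCl
Why: Williamson-type O-alkylation; the 4-OH is the more acidic phenol and the only one not held in a hydrogen bond to the acetyl group, so one equivalent of MOMCl should protect O4 alone.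

Step 2
Reactants: 2 1-[2-hydroxy-4-(methoxymethoxy)phenyl]ethanone; 3 3,4-dimethoxybenzyl chloride
Product: 4 1-[2-(3,4-dimethoxybenzyloxy)-4-(methoxymethoxy)phenyl]ethanone
Conditions: K2CO3, n-Bu4NI (cat.), DMF, 60 °C
Reagents that add atoms: none
Why: Williamson ether synthesis; in warm DMF the carbonate frees the chelated 2-OH as its phenoxide, which displaces chloride from the reactive benzylic chloride under iodide catalysis, and the MOM acetal is inert to base.

Step 3
Reactants: 4 1-[2-(3,4-dimethoxybenzyloxy)-4-(methoxymethoxy)phenyl]ethanone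
Product: 6 2-diazo-1-[2-(3,4-dimethoxybenzyloxy)-4-(methoxymethoxy)phenyl]ethanone, via trifluoroacetyl diketone 5 (not isolated)
Conditions: LiN(SiMe3)2, THF, −78 °C; CF3CO2CH2CF3; cold dilute aq. HCl work-up; then MsN3, Et3N, H2O, MeCN, rt
Reagents that add atoms: methanesulfonyl azide, CS(=O)(=O)N=[N+]=[N-] (the two diazo nitrogens); 2,2,2-trifluoroethyl trifluoroacetate, O=C(OCC(F)(F)F)C(F)(F)F (the trifluoroacetyl group of 5 only, lost again on the way to 6)
Why: Detrifluoroacetylative (Regitz-type) diazo transfer; the methyl ketone has one enolisable site, its lithium enolate is acylated in a Claisen condensation to the activated diketone 5, and the sulfonyl azide then transfers N2 to C3 with loss of the trifluoroacetyl group as the sulfonamide, which gives the terminal diazoketone without diazomethane.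

Step 4
Reactants: 6 2-diazo-1-[2-(3,4-dimethoxybenzyloxy)-4-(methoxymethoxy)phenyl]ethanone
Product: 7 (2S)-2-(3,4-dimethoxyphenyl)-7-(methoxymethoxy)chroman-4-one
Conditions: Rh2(PTTL)4 (2 mol%, whichever enantiomer gives 2S), CH2Cl2, 0 °C to rt, slow addition of 6
Reagents that add atoms: none
Why: The dirhodium catalyst (divalent rhodium) attacks the diazo carbon of 6 and expels N2; the rhodium carbenoid at C3 then engages one benzylic C–H bond of the O–CH2–aryl group in a three-centre transition state, hydrogen passing to C3 with hydridic character while C2–C3 forms and the catalyst is released. The closest known reaction type is the intramolecular C–H insertion of 2-alkoxyphenyl diazoketones alpha to the ether oxygen under dirhodium carboxylate catalysis, which gives chroman-4-ones and has been run with chiral carboxylates. Ring C closes as a six-membered ring by 1,6-insertion through C3–C4–C4a–C8a–O1–C2; no other sp3 C–H bond lies within reach of the carbenoid. The C2 stereocentre is set by the catalyst alone, because the chiral pocket formed by the phthalimido groups of the tert-leucinate ligands should admit only one of the two enantiotopic benzylic hydrogens. The selectivity needed is insertion over capture of the carbenoid by the O1 lone pair (five-membered oxonium ylide, then 1,2-shift of the benzyl group) and over addition to ring B; it rests on the double activation of the C–H bond by O1 and the electron-rich dimethoxyphenyl ring, on the low donor strength of O1, which is conjugated with the aryl ketone, and on the seven- or eight-membered transition state that ring B would need. CH2Cl2 is used because an arene solvent could be attacked by this acceptor-only carbenoid, slow addition suppresses carbene dimer formation, and no alkene is present yet.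

Step 5
Reactants: 7 (2S)-2-(3,4-dimethoxyphenyl)-7-(methoxymethoxy)chroman-4-one
Product: 8 (2S)-2-(3,4-dimethoxyphenyl)-7-hydroxychroman-4-one
Conditions: HCl (2 M aq.), THF, 40 °C, stopped at full conversion
Reagents that add atoms: none
Why: Acid hydrolysis of the MOM acetal; the acetal should ionise far more readily than the O1–C2 bond, whose oxygen is part of a vinylogous ester, so dilute acid at moderate temperature is expected to free the phenol without opening ring C or touching the aryl methyl ethers.

Step 6
Reactants: 8 (2S)-2-(3,4-dimethoxyphenyl)-7-hydroxychroman-4-one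
Product: 9 (2S)-2-(3,4-dimethoxyphenyl)-7-hydroxy-6,8-diiodochroman-4-one
Conditions: BnMe3N·ICl2 (2.2 equiv), NaHCO3, CH2Cl2–MeOH, rt
Reagents that add atoms: benzyltrimethylammonium dichloroiodate, C[N+](C)(C)Cc1ccccc1.Cl[I-]Cl
Why: Electrophilic aromatic iodination; under bicarbonate the acidic 7-OH (para to the ketone) reacts as its phenoxide at its two free ortho positions C6 and C8, the only activated sites of ring A, while the aryl ether ring B is far less reactive toward this mild reagent and the weak base should not open ring C.

Step 7
Reactants: 9 (2S)-2-(3,4-dimethoxyphenyl)-7-hydroxy-6,8-diiodochroman-4-one; 10 tributyl(3-methylbut-2-enyl)stannane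
Product: 11 (2S)-2-(3,4-dimethoxyphenyl)-7-hydroxy-6,8-bis(3-methylbut-2-enyl)chroman-4-one (IN0946)
Conditions: 10 (3 equiv), Pd(PPh3)4 (10 mol%), degassed DMF, 90 °C; aq. KF work-up, no acid
Reagents that add atoms: none
Why: Double Stille coupling; zerovalent palladium inserts into each C–I bond, the prenylstannane transmetalates to a prenylpalladium species that should couple at its less hindered primary terminus to give the linear 3-methylbut-2-enyl groups, and the neutral conditions leave the free phenol, the ketone and the C2 stereocentre alone.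

**Compound list**

1 | 2,4-dihydroxyacetophenone | CC(=O)c1ccc(O)cc1O | starting material
2 | 1-[2-hydroxy-4-(methoxymethoxy)phenyl]ethanone | CC(=O)c1ccc(OCOC)cc1O | intermediate
3 | 3,4-dimethoxybenzyl chloride | COc1ccc(CCl)cc1OC | starting material
4 | 1-[2-(3,4-dimethoxybenzyloxy)-4-(methoxymethoxy)phenyl]ethanone | CC(=O)c1ccc(OCOC)cc1OCc1ccc(OC)c(OC)c1 | intermediate
5 | 4,4,4-trifluoro-1-[2-(3,4-dimethoxybenzyloxy)-4-(methoxymethoxy)phenyl]butane-1,3-dione (trifluoroacetyl diketone, not isolated) | COCOc1ccc(C(=O)CC(=O)C(F)(F)F)c(OCc2ccc(OC)c(OC)c2)c1 | intermediate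
6 | 2-diazo-1-[2-(3,4-dimethoxybenzyloxy)-4-(methoxymethoxy)phenyl]ethanone | COCOc1ccc(C(=O)C=[N+]=[N-])c(OCc2ccc(OC)c(OC)c2)c1 | intermediate
7 | (2S)-2-(3,4-dimethoxyphenyl)-7-(methoxymethoxy)chroman-4-one | COc1ccc([C@@H]2CC(=O)c3ccc(OCOC)cc3O2)cc1OC | intermediate
8 | (2S)-2-(3,4-dimethoxyphenyl)-7-hydroxychroman-4-one | COc1ccc([C@@H]2CC(=O)c3ccc(O)cc3O2)cc1OC | intermediate
9 | (2S)-2-(3,4-dimethoxyphenyl)-7-hydroxy-6,8-diiodochroman-4-one | COc1ccc([C@@H]2CC(=O)c3cc(I)c(O)c(I)c3O2)cc1OC | intermediate
10 | tributyl(3-methylbut-2-enyl)stannane | CCCC[Sn](CCCC)(CCCC)CC=C(C)C | starting material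
11 | (2S)-2-(3,4-dimethoxyphenyl)-7-hydroxy-6,8-bis(3-methylbut-2-enyl)chroman-4-one (IN0946) | COc1ccc([C@@H]2CC(=O)c3cc(CC=C(C)C)c(O)c(CC=C(C)C)c3O2)cc1OC | target

**Step count and risks**

Total step count: 7. Longest linear sequence: 7 steps (1 to 11).

Steps most likely to fail:

1. Step 4. The carbenoid may be captured by the O1 lone pair (ylide formation and 1,2-benzyl shift) faster than it inserts, or the catalyst may distinguish the two enantiotopic hydrogens poorly because the carbenoid carbon is unsubstituted. Fallback: ring C is bought in as a chromone and C2 is set by asymmetric conjugate addition, so that the C2–aryl bond is formed in place of C2–C3. The fallback sets out from 2. Condensation with N,N-dimethylformamide dimethyl acetal (neat, 90 °C) should give (E)-3-(dimethylamino)-1-[2-hydroxy-4-(methoxymethoxy)phenyl]prop-2-en-1-one F1. This closes in warm AcOH, with loss of dimethylamine, to 7-(methoxymethoxy)-4H-chromen-4-one F2. Conjugate addition of 3,4-dimethoxyphenylboronic acid to F2 with Pd(OCOCF3)2 and the chiral pyridine-oxazoline ligand 4-tert-butyl-2-(pyridin-2-yl)-4,5-dihydrooxazole (NH4PF6, H2O, 1,2-dichloroethane, 60 °C), the ligand enantiomer chosen for 2S, returns to the route at 7.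

2. Step 7. Transmetalation of the prenylstannane may deliver the branched 1,1-dimethylallyl isomer at one or both positions, or the second coupling next to the free phenol may stall and leave reduced or mono-coupled material. Fallback: the prenyl groups are built in two stages from 9. Double Stille coupling with allyltributylstannane (Pd(PPh3)4, DMF, 90 °C), which has no regiochemical ambiguity, should give (2S)-6,8-diallyl-2-(3,4-dimethoxyphenyl)-7-hydroxychroman-4-one F3. Cross-metathesis of both allyl groups with 2-methylbut-2-ene (co-solvent) and the second-generation Grubbs catalyst RuCl2(=CHPh)(PCy3)(H2IMes) in CH2Cl2 at 40 °C, with loss of propene, then reaches the target 11.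

3. Step 5. Acid may open ring C, either by heterolysis of the benzylic C2–O1 bond assisted by the para-methoxy group or by retro-oxa-Michael reaction through the enol, and reclosure would erode the enantiomeric purity set in step 4. Fallback: O7 is carried as a benzyl ether and freed by neutral hydrogenolysis. The fallback sets out from 1. Benzyl bromide with K2CO3 in acetone should give 1-[4-(benzyloxy)-2-hydroxyphenyl]ethanone F4, and alkylation with 3 as in step 2 gives 1-[4-(benzyloxy)-2-(3,4-dimethoxybenzyloxy)phenyl]ethanone F5. Diazo transfer as in step 3 passes through 1-[4-(benzyloxy)-2-(3,4-dimethoxybenzyloxy)phenyl]-4,4,4-trifluorobutane-1,3-dione F6 to 1-[4-(benzyloxy)-2-(3,4-dimethoxybenzyloxy)phenyl]-2-diazoethanone F7. Insertion as in step 4 gives (2S)-7-(benzyloxy)-2-(3,4-dimethoxyphenyl)chroman-4-one F8. Hydrogenolysis (H2, Pd/C, EtOAc, rt), in which the exocyclic benzyl aryl ether should cleave well before the hindered cyclic C2–O1 bond, returns to the route at 8.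

**Further compounds**

F1 | step 4 | (E)-3-(dimethylamino)-1-[2-hydroxy-4-(methoxymethoxy)phenyl]prop-2-en-1-one | CN(C)/C=C/C(=O)c1ccc(OCOC)cc1O
F2 | step 4 | 7-(methoxymethoxy)-4H-chromen-4-one | O=c1ccoc2cc(OCOC)ccc12
F3 | step 7 | (2S)-6,8-diallyl-2-(3,4-dimethoxyphenyl)-7-hydroxychroman-4-one | COc1ccc([C@@H]2CC(=O)c3cc(CC=C)c(O)c(CC=C)c3O2)cc1OC
F4 | step 5 | 1-[4-(benzyloxy)-2-hydroxyphenyl]ethanone | CC(=O)c1ccc(OCc2ccccc2)cc1O
F5 | step 5 | 1-[4-(benzyloxy)-2-(3,4-dimethoxybenzyloxy)phenyl]ethanone | CC(=O)c1ccc(OCc2ccccc2)cc1OCc1ccc(OC)c(OC)c1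
F6 | step 5 | 1-[4-(benzyloxy)-2-(3,4-dimethoxybenzyloxy)phenyl]-4,4,4-trifluorobutane-1,3-dione | O=C(CC(=O)C(F)(F)F)c1ccc(OCc2ccccc2)cc1OCc1ccc(OC)c(OC)c1
F7 | step 5 | 1-[4-(benzyloxy)-2-(3,4-dimethoxybenzyloxy)phenyl]-2-diazoethanone | [N-]=[N+]=CC(=O)c1ccc(OCc2ccccc2)cc1OCc1ccc(OC)c(OC)c1
F8 | step 5 | (2S)-7-(benzyloxy)-2-(3,4-dimethoxyphenyl)chroman-4-one | COc1ccc([C@@H]2CC(=O)c3ccc(OCc4ccccc4)cc3O2)cc1OC
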